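**Retrosynthetic overview**

1. Target 35 ← diol 33 (acetylation of the primary C13–OH) ← silylated bicycle 32 (one HF treatment: three Si–O cleavages and Peterson unveiling of the C11=C12 methylene).
2. 32 ← vinylallenyl ketone 31 by intramolecular Diels–Alder reaction: bonds C3–C4 and C5–C10 form and rings A and B close in the same event. The feature used is the linear dienone O=C8–C9=C10–C1=C2 that spans rings B and A, flanked by the C3 acyloxy group and the cis C4/C5 methyl pair, which is exactly the product pattern of a vinylallene [4+2].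
3. 31 ← skipped enynone 30 (amine base) ← open-chain aldehyde 27 + alkyne 13. Alkyne 13 already carries the side chain as a (Z)-enol ester (Ru-catalysed addition of acid 7 to diyne 11), so the C3 ester is never installed on the ring.
4. 27 ← β-keto ester 20 (catalytic asymmetric α-hydroxylation sets C7, from which C3, C4 and C5 are relayed) ← Johnson–Claisen ester 17 + Weinreb amide 18.
5. Ring order: no ring before step 15; rings A and B are then formed together from an acyclic precursor.

Key step: step 15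

**Remarks (assumptions)**

- Atom labels C1–C15 follow the eremophilane numbering of the target in every intermediate (C11–C13 = three-carbon unit on C7, C14 = methyl on C5, C15 = methyl on C4).
- (R)-2-Methylbutan-1-ol 1 and Weinreb amide 18 are taken as purchasable.
- The facial sense of the titanium catalyst in step 9 on this open-chain keto ester is assumed; if it proves opposite, the mirror-image ligand is used and nothing else changes.

**Route**

Step 1
Reactants: 1 (R)-2-methylbutan-1-ol; 2 2-(triphenylphosphoranylidene)propanal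
Product: 4 (2E,4R)-2,4-dimethylhex-2-enal, via (R)-2-methylbutanal 3 (not isolated)
Conditions: Dess–Martin periodinane, CH2Cl2, 0 °C → rt; then 2, 40 °C
Reagents that add atoms: 2-(triphenylphosphoranylidene)propanal 2, `CC(C=O)=P(c1ccccc1)(c1ccccc1)c1ccccc1`
Why: Base-free Dess–Martin oxidation gives the α-branched aldehyde, and the stabilised formyl ylide (Wittig reaction) converts it in the same flask into the (E)-enal; the stereocentre is bought with 1 and is not touched.

Step 2
Reactants: 4 (2E,4R)-2,4-dimethylhex-2-enal; 5 triethyl phosphonoacetate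
Product: 6 ethyl (2E,4E,6R)-4,6-dimethylocta-2,4-dienoate
Conditions: NaH, THF, 0 °C → rt
Reagents that add atoms: triethyl phosphonoacetate 5, `CCOC(=O)CP(=O)(OCC)OCC`
Why: Horner–Wadsworth–Emmons olefination of an enal with a stabilised phosphonate anion gives the (2E)-dienoate.

Step 3
Reactants: 6 ethyl (2E,4E,6R)-4,6-dimethylocta-2,4-dienoate
Product: 7 (2E,4E,6R)-4,6-dimethylocta-2,4-dienoic acid
Conditions: LiOH·H2O, THF/MeOH/H2O, rt; aq. HCl
Reagents that add atoms: lithium hydroxide, `[Li+].[OH-]`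
Why: Saponification of an unhindered ethyl ester that has no epimerisable centre next to the carboxyl group.

Step 4
Reactants: 8 ethynyltrimethylsilane; 9 3-bromoprop-1-yne (propargyl bromide)
Product: 11 trimethyl(penta-1,4-diyn-1-yl)silane, via [(trimethylsilyl)ethynyl]magnesium bromide 10 (not isolated)
Conditions: EtMgBr, THF, 0 °C → rt; then CuCl (cat.), 9, 50 °C
Reagents that add atoms: 3-bromoprop-1-yne 9, `C#CCBr`
Why: Copper-catalysed coupling of an alkynyl Grignard reagent with propargyl bromide is the standard entry to skipped diynes.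

Step 5
Reactants: 11 trimethyl(penta-1,4-diyn-1-yl)silane; 7 (2E,4E,6R)-4,6-dimethylocta-2,4-dienoic acid
Product: 12 (1Z)-5-(trimethylsilyl)pent-1-en-4-yn-1-yl (2E,4E,6R)-4,6-dimethylocta-2,4-dienoate
Conditions: Ru(η3-2-methylallyl)2[Ph2P(CH2)4PPh2] (2 mol %), toluene, 60 °C
Reagents that add atoms: (2E,4E,6R)-4,6-dimethylocta-2,4-dienoic acid 7, `OC(=O)/C=C/C(C)=C/[C@H](C)CC`
Why: Ruthenium-catalysed anti-Markovnikov addition of a carboxylic acid to a terminal alkyne (through a ruthenium vinylidene) gives the (Z)-enol ester by trans addition; the silylated alkyne cannot form a vinylidene and stays untouched.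

Step 6
Reactants: 12 (1Z)-5-(trimethylsilyl)pent-1-en-4-yn-1-yl (2E,4E,6R)-4,6-dimethylocta-2,4-dienoate
Product: 13 (1Z)-pent-1-en-4-yn-1-yl (2E,4E,6R)-4,6-dimethylocta-2,4-dienoate
Conditions: AgNO3 (10 mol %), acetone/H2O, rt
Reagents that add atoms: none
Why: Silver-catalysed protodesilylation of an alkynylsilane runs at neutral pH, which the enol ester and the skipped enyne tolerate.

Step 7
Reactants: 14 3-methylbut-3-en-2-ol (racemic); 15 trimethyl orthoacetate
Product: 17 methyl (4E)-4-methylhex-4-enoate, via mixed ketene acetal 16 (not isolated)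
Conditions: EtCO2H (cat.), 140 °C, methanol distilled off
Reagents that add atoms: trimethyl orthoacetate 15, `CC(OC)(OC)OC`
Why: Johnson orthoester Claisen rearrangement; the chair transition state with the carbinol methyl group equatorial gives the (E)-trisubstituted alkene, the later C4=C5 with its two methyl groups cis.

Step 8
Reactants: 17 methyl (4E)-4-methylhex-4-enoate; 18 2-[(tert-butyldimethylsilyl)oxy]-N-methoxy-N-methylacetamide
Product: 20 methyl (4E)-2-{[(tert-butyldimethylsilyl)oxy]acetyl}-4-methylhex-4-enoate (racemic), via lithium ester enolate 19 (not isolated)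
Conditions: LiN(i-Pr)2, THF, −78 °C; then 18, −78 → −20 °C; aq. NH4Cl
Reagents that add atoms: 2-[(tert-butyldimethylsilyl)oxy]-N-methoxy-N-methylacetamide 18, `CON(C)C(=O)CO[Si](C)(C)C(C)(C)C`
Why: Claisen-type C-acylation of an ester enolate with a Weinreb amide, whose stable tetrahedral adduct prevents a second addition.

Step 9
Reactants: 20 methyl (4E)-2-{[(tert-butyldimethylsilyl)oxy]acetyl}-4-methylhex-4-enoate; 21 3-(4-nitrophenyl)-2-(phenylsulfonyl)oxaziridine
Product: 22 methyl (2S,4E)-2-{[(tert-butyldimethylsilyl)oxy]acetyl}-2-hydroxy-4-methylhex-4-enoate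
Conditions: TiCl2(MeCN)2[(4R,5R)-2,2-dimethyl-α,α,α′,α′-tetra(1-naphthyl)-1,3-dioxolane-4,5-dimethanolate] (5 mol %), CH2Cl2, rt
Reagents that add atoms: 3-(4-nitrophenyl)-2-(phenylsulfonyl)oxaziridine 21, `O=S(=O)(c1ccccc1)N1OC1c1ccc(cc1)[N+](=O)[O-]`
Why: Lewis-acid-catalysed enantioselective α-hydroxylation of a β-keto ester: the chiral titanium enolate is oxidised on one face by the oxaziridine, which sets C7 (S), the only stereocentre of the core made by a catalyst.

Step 10
Reactants: 22 methyl (2S,4E)-2-{[(tert-butyldimethylsilyl)oxy]acetyl}-2-hydroxy-4-methylhex-4-enoate; 23 (trimethylsilyl)methylmagnesium chloride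
Product: 24 methyl (2S,4E)-2-hydroxy-2-{1-[(tert-butyldimethylsilyl)oxy]-2-hydroxy-3-(trimethylsilyl)propan-2-yl}-4-methylhex-4-enoate (both configurations at the new carbinol C11)
Conditions: 23 (3 equiv), LaCl3·2LiCl, THF, −78 → −20 °C; aq. NH4Cl
Reagents that add atoms: (trimethylsilyl)methylmagnesium chloride 23, `C[Si](C)(C)C[Mg]Cl`
Why: Chelation-assisted Grignard addition to the ketone beside the ester gives a β-hydroxysilane as a latent C11=C12 methylene (Peterson precursor); it is carried in this form because a free 1,1-disubstituted alkene on C7 would be a second dienophile on a three-atom tether in step 15, and the configuration of the new carbinol is lost later.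

Step 11
Reactants: 24 methyl (2S,4E)-2-hydroxy-2-{1-[(tert-butyldimethylsilyl)oxy]-2-hydroxy-3-(trimethylsilyl)propan-2-yl}-4-methylhex-4-enoate; 25 triethylsilyl trifluoromethanesulfonate
Product: 26 methyl (2S,4E)-2-{1-[(tert-butyldimethylsilyl)oxy]-2-[(triethylsilyl)oxy]-3-(trimethylsilyl)propan-2-yl}-4-methyl-2-[(triethylsilyl)oxy]hex-4-enoate
Conditions: 25 (3 equiv), 2,6-lutidine, CH2Cl2, −78 → 0 °C
Reagents that add atoms: triethylsilyl trifluoromethanesulfonate 25, `CC[Si](CC)(CC)OS(=O)(=O)C(F)(F)F`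
Why: A silyl triflate with a hindered pyridine base silylates tertiary alcohols, and both hydroxyl groups must be capped before the hydride and organolithium steps.

Step 12
Reactants: 26 methyl (2S,4E)-2-{1-[(tert-butyldimethylsilyl)oxy]-2-[(triethylsilyl)oxy]-3-(trimethylsilyl)propan-2-yl}-4-methyl-2-[(triethylsilyl)oxy]hex-4-enoate
Product: 27 (2S,4E)-2-{1-[(tert-butyldimethylsilyl)oxy]-2-[(triethylsilyl)oxy]-3-(trimethylsilyl)propan-2-yl}-4-methyl-2-[(triethylsilyl)oxy]hex-4-enal
Conditions: i-Bu2AlH, CH2Cl2, −78 °C; aq. potassium sodium tartrate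
Reagents that add atoms: none
Why: Low-temperature i-Bu2AlH reduction of an α-silyloxy ester stops at the aldehyde through the stable aluminium hemiacetal; the aldehyde has no α-hydrogen, so C7 cannot epimerise.

Step 13
Reactants: 27 (2S,4E)-2-{1-[(tert-butyldimethylsilyl)oxy]-2-[(triethylsilyl)oxy]-3-(trimethylsilyl)propan-2-yl}-4-methyl-2-[(triethylsilyl)oxy]hex-4-enal; 13 (1Z)-pent-1-en-4-yn-1-yl (2E,4E,6R)-4,6-dimethylocta-2,4-dienoate
Product: 29 (1Z,7R,9E)-6-hydroxy-9-methyl-7-{1-[(tert-butyldimethylsilyl)oxy]-2-[(triethylsilyl)oxy]-3-(trimethylsilyl)propan-2-yl}-7-[(triethylsilyl)oxy]undeca-1,9-dien-4-yn-1-yl (2E,4E,6R)-4,6-dimethylocta-2,4-dienoate (both epimers at the carbinol C8; same spatial arrangement at C7 as in 27), via lithium acetylide 28 (not isolated)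
Conditions: 13 (1.3 equiv), LiN(SiMe3)2, THF, −78 °C; then 27, −78 °C; aq. NH4Cl at −78 °C
Reagents that add atoms: (1Z)-pent-1-en-4-yn-1-yl (2E,4E,6R)-4,6-dimethylocta-2,4-dienoate 13, `C#CC/C=C\OC(=O)/C=C/C(C)=C/[C@H](C)CC`
Why: 1,2-Addition of a lithium acetylide to an aldehyde joins the two fragments; the hindered amide base at −78 °C metalates the alkyne without attacking the enol ester, and the new carbinol is oxidised in the next step.

Step 14
Reactants: 29 propargylic alcohol (both C8 epimers)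
Product: 30 (1Z,7S,9E)-9-methyl-6-oxo-7-{1-[(tert-butyldimethylsilyl)oxy]-2-[(triethylsilyl)oxy]-3-(trimethylsilyl)propan-2-yl}-7-[(triethylsilyl)oxy]undeca-1,9-dien-4-yn-1-yl (2E,4E,6R)-4,6-dimethylocta-2,4-dienoate
Conditions: Dess–Martin periodinane, pyridine, CH2Cl2, 0 °C
Reagents that add atoms: none
Why: Dess–Martin oxidation converts a propargylic alcohol into the ynone under buffered, non-basic conditions, so the skipped enyne is not isomerised at this stage.

Step 15
Reactants: 30 skipped enynone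
Product: 32 (3S,4S,5S,7S)-13-[(tert-butyldimethylsilyl)oxy]-8-oxo-7,11-bis[(triethylsilyl)oxy]-12-(trimethylsilyl)eremophila-1,9-dien-3-yl (2E,4E,6R)-4,6-dimethylocta-2,4-dienoate, via vinylallenyl ketone 31 (not isolated)
Conditions: Et3N (0.2 equiv), 2,6-di-tert-butyl-4-methylphenol (cat.), toluene (0.005 M), 25 → 90 °C
Reagents that add atoms: none
Why: Et3N removes a proton from the doubly activated C1 methylene of ynone 30 and reprotonation at C9 (1,3-prototropy) gives vinylallenyl ketone 31, whose diene C10=C1–C2=C3 adds suprafacially to the tethered (E)-C4=C5 alkene in a concerted [4+2] cycloaddition. The closest known reaction type is the type 1 intramolecular Diels–Alder reaction of vinylallenes fed by ynone–allenone isomerisation; vinylallenes react on mild heating because the sp carbon C10 carries no inside substituent, which also lets the (Z)-acyloxy group sit inside. Ring A is closed as the new cyclohexene (bonds C3–C4 and C5–C10), ring B is closed by the same C5–C10 bond through the four-atom tether C9–C8–C7–C6 held exo on C5, and the second allene π bond remains as the ring B alkene C9=C10 conjugated to C8=O. C4 and C5 should come out cis because the two methyl groups are cis on the (E)-alkene, and C3–O trans to them because the inside oxygen of the (Z)-enol ester ends on the face of the exo groups. The absolute sense is relayed from C7: the two allene epimers interconvert through the enolate under Et3N, and the one expected to react places the forming ring B in a half-chair with the C5 methyl axial, the C7 silyloxy group axial beside it and the very large C11 group equatorial. The step needs chemoselectivity, secured because the tiglyl alkene is the only π bond within reach while C12 is still masked, and a cycloaddition faster than proton drift into the conjugated enynone, which is why only a weak amine base in catalytic amount is used.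

Step 16
Reactants: 32 silylated bicyclic dienone
Product: 33 (3S,4S,5S,7S)-7,13-dihydroxy-8-oxoeremophila-1,9,11(12)-trien-3-yl (2E,4E,6R)-4,6-dimethylocta-2,4-dienoate
Conditions: 48 % aq. HF, MeCN, 0 °C → rt
Reagents that add atoms: none
Why: Aqueous HF cleaves the three silyl ethers, and the freed tertiary β-hydroxysilane undergoes acid-promoted Peterson elimination, which can only give the C11=C12 methylene.

Step 17
Reactants: 33 diol; 34 acetic anhydride
Product: 35 (3S,4S,5S,7S)-13-acetoxy-7-hydroxy-8-oxoeremophila-1,9,11(12)-trien-3-yl (2E,4E,6R)-4,6-dimethylocta-2,4-dienoate (target)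
Conditions: 34 (1.2 equiv), pyridine, CH2Cl2, 0 °C
Reagents that add atoms: acetic anhydride 34, `CC(=O)OC(C)=O`
Why: Acylation of the primary allylic alcohol is far faster than that of the tertiary α-ketol hydroxyl group, so a small excess of anhydride should give the 13-acetate only.

**Compound list**

1 | (R)-2-methylbutan-1-ol | `CC[C@@H](C)CO` | starting material
2 | 2-(triphenylphosphoranylidene)propanal | `CC(C=O)=P(c1ccccc1)(c1ccccc1)c1ccccc1` | starting material
3 | (R)-2-methylbutanal | `CC[C@@H](C)C=O` | intermediate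
4 | (2E,4R)-2,4-dimethylhex-2-enal | `CC[C@@H](C)/C=C(\C)C=O` | intermediate
5 | triethyl phosphonoacetate | `CCOC(=O)CP(=O)(OCC)OCC` | starting material
6 | ethyl (2E,4E,6R)-4,6-dimethylocta-2,4-dienoate | `CCOC(=O)/C=C/C(C)=C/[C@H](C)CC` | intermediate
7 | (2E,4E,6R)-4,6-dimethylocta-2,4-dienoic acid | `OC(=O)/C=C/C(C)=C/[C@H](C)CC` | intermediate
8 | ethynyltrimethylsilane | `C#C[Si](C)(C)C` | starting material
9 | 3-bromoprop-1-yne | `C#CCBr` | starting material
10 | [(trimethylsilyl)ethynyl]magnesium bromide | `C[Si](C)(C)C#C[Mg]Br` | intermediate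
11 | trimethyl(penta-1,4-diyn-1-yl)silane | `C#CCC#C[Si](C)(C)C` | intermediate
12 | (1Z)-5-(trimethylsilyl)pent-1-en-4-yn-1-yl (2E,4E,6R)-4,6-dimethylocta-2,4-dienoate | `C[Si](C)(C)C#CC/C=C\OC(=O)/C=C/C(C)=C/[C@H](C)CC` | intermediate
13 | (1Z)-pent-1-en-4-yn-1-yl (2E,4E,6R)-4,6-dimethylocta-2,4-dienoate | `C#CC/C=C\OC(=O)/C=C/C(C)=C/[C@H](C)CC` | intermediate
14 | 3-methylbut-3-en-2-ol (racemic) | `CC(O)C(C)=C` | starting material
15 | trimethyl orthoacetate | `CC(OC)(OC)OC` | starting material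
16 | mixed ketene acetal, 3-[(1-methoxyethenyl)oxy]-2-methylbut-1-ene | `C=C(OC)OC(C)C(C)=C` | intermediate
17 | methyl (4E)-4-methylhex-4-enoate | `COC(=O)CC/C(C)=C/C` | intermediate
18 | 2-[(tert-butyldimethylsilyl)oxy]-N-methoxy-N-methylacetamide | `CON(C)C(=O)CO[Si](C)(C)C(C)(C)C` | starting material
19 | lithium enolate of 17 | `COC(O[Li])=CC/C(C)=C/C` | intermediate
20 | methyl (4E)-2-{[(tert-butyldimethylsilyl)oxy]acetyl}-4-methylhex-4-enoate (racemic) | `COC(=O)C(C/C(C)=C/C)C(=O)CO[Si](C)(C)C(C)(C)C` | intermediate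
21 | 3-(4-nitrophenyl)-2-(phenylsulfonyl)oxaziridine (racemic) | `O=S(=O)(c1ccccc1)N1OC1c1ccc(cc1)[N+](=O)[O-]` | starting material
22 | methyl (2S,4E)-2-{[(tert-butyldimethylsilyl)oxy]acetyl}-2-hydroxy-4-methylhex-4-enoate | `CC(C)(C)[Si](C)(C)OCC(=O)[C@@](C(=O)OC)(O)C/C(C)=C/C` | intermediate
23 | (trimethylsilyl)methylmagnesium chloride | `C[Si](C)(C)C[Mg]Cl` | starting material
24 | methyl (2S,4E)-2-hydroxy-2-{1-[(tert-butyldimethylsilyl)oxy]-2-hydroxy-3-(trimethylsilyl)propan-2-yl}-4-methylhex-4-enoate (C11 epimers) | `CC(C)(C)[Si](C)(C)OCC(O)(C[Si](C)(C)C)[C@@](C(=O)OC)(O)C/C(C)=C/C` | intermediate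
25 | triethylsilyl trifluoromethanesulfonate | `CC[Si](CC)(CC)OS(=O)(=O)C(F)(F)F` | starting material
26 | methyl (2S,4E)-2-{1-[(tert-butyldimethylsilyl)oxy]-2-[(triethylsilyl)oxy]-3-(trimethylsilyl)propan-2-yl}-4-methyl-2-[(triethylsilyl)oxy]hex-4-enoate | `CC(C)(C)[Si](C)(C)OCC(O[Si](CC)(CC)CC)(C[Si](C)(C)C)[C@@](C(=O)OC)(O[Si](CC)(CC)CC)C/C(C)=C/C` | intermediate
27 | (2S,4E)-2-{1-[(tert-butyldimethylsilyl)oxy]-2-[(triethylsilyl)oxy]-3-(trimethylsilyl)propan-2-yl}-4-methyl-2-[(triethylsilyl)oxy]hex-4-enal | `CC(C)(C)[Si](C)(C)OCC(O[Si](CC)(CC)CC)(C[Si](C)(C)C)[C@@](C=O)(O[Si](CC)(CC)CC)C/C(C)=C/C` | intermediate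
28 | lithium acetylide of 13 | `[Li]C#CC/C=C\OC(=O)/C=C/C(C)=C/[C@H](C)CC` | intermediate
29 | (1Z,7R,9E)-6-hydroxy-9-methyl-7-{1-[(tert-butyldimethylsilyl)oxy]-2-[(triethylsilyl)oxy]-3-(trimethylsilyl)propan-2-yl}-7-[(triethylsilyl)oxy]undeca-1,9-dien-4-yn-1-yl (2E,4E,6R)-4,6-dimethylocta-2,4-dienoate (C8 epimers) | `CC(C)(C)[Si](C)(C)OCC(O[Si](CC)(CC)CC)(C[Si](C)(C)C)[C@@](C(O)C#CC/C=C\OC(=O)/C=C/C(C)=C/[C@H](C)CC)(O[Si](CC)(CC)CC)C/C(C)=C/C` | intermediate
30 | (1Z,7S,9E)-9-methyl-6-oxo-7-{1-[(tert-butyldimethylsilyl)oxy]-2-[(triethylsilyl)oxy]-3-(trimethylsilyl)propan-2-yl}-7-[(triethylsilyl)oxy]undeca-1,9-dien-4-yn-1-yl (2E,4E,6R)-4,6-dimethylocta-2,4-dienoate | `CC(C)(C)[Si](C)(C)OCC(O[Si](CC)(CC)CC)(C[Si](C)(C)C)[C@@](C(=O)C#CC/C=C\OC(=O)/C=C/C(C)=C/[C@H](C)CC)(O[Si](CC)(CC)CC)C/C(C)=C/C` | intermediate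
31 | (1Z,7S,9E)-9-methyl-6-oxo-7-{1-[(tert-butyldimethylsilyl)oxy]-2-[(triethylsilyl)oxy]-3-(trimethylsilyl)propan-2-yl}-7-[(triethylsilyl)oxy]undeca-1,3,4,9-tetraen-1-yl (2E,4E,6R)-4,6-dimethylocta-2,4-dienoate (both allene epimers) | `CC(C)(C)[Si](C)(C)OCC(O[Si](CC)(CC)CC)(C[Si](C)(C)C)[C@@](C(=O)C=C=C/C=C\OC(=O)/C=C/C(C)=C/[C@H](C)CC)(O[Si](CC)(CC)CC)C/C(C)=C/C` | intermediate
32 | (3S,4S,5S,7S)-13-[(tert-butyldimethylsilyl)oxy]-8-oxo-7,11-bis[(triethylsilyl)oxy]-12-(trimethylsilyl)eremophila-1,9-dien-3-yl (2E,4E,6R)-4,6-dimethylocta-2,4-dienoate (C11 epimers) | `CC(C)(C)[Si](C)(C)OCC(O[Si](CC)(CC)CC)(C[Si](C)(C)C)[C@@]1(O[Si](CC)(CC)CC)C[C@]2(C)C(=CC1=O)C=C[C@H](OC(=O)/C=C/C(C)=C/[C@H](C)CC)[C@H]2C` | intermediate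
33 | (3S,4S,5S,7S)-7,13-dihydroxy-8-oxoeremophila-1,9,11(12)-trien-3-yl (2E,4E,6R)-4,6-dimethylocta-2,4-dienoate | `C=C(CO)[C@@]1(O)C[C@]2(C)C(=CC1=O)C=C[C@H](OC(=O)/C=C/C(C)=C/[C@H](C)CC)[C@H]2C` | intermediate
34 | acetic anhydride | `CC(=O)OC(C)=O` | starting material
35 | (3S,4S,5S,7S)-13-acetoxy-7-hydroxy-8-oxoeremophila-1,9,11(12)-trien-3-yl (2E,4E,6R)-4,6-dimethylocta-2,4-dienoate | `C=C(COC(C)=O)[C@@]1(O)C[C@]2(C)C(=CC1=O)C=C[C@H](OC(=O)/C=C/C(C)=C/[C@H](C)CC)[C@H]2C` | target

**Step count and risks**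

Total step count: 17. Longest linear sequence: 11 steps (steps 7–17, from 14 to 35).

Steps most likely to fail:

1. Step 15. The cycloaddition through an unactivated trisubstituted alkene may be slower than base-mediated proton drift from the skipped position into full conjugation, which would destroy the diene and scramble the enol ester geometry. The relay from C7 to the diene face may also be weak.
Fallback (conventional silyloxytriene Diels–Alder reaction, then dehydrogenation; no allene, no base during the cycloaddition), from 30 back to 32. Semihydrogenation of ynone 30 (H2, Pd/CaCO3 poisoned by Pb(OAc)2, quinoline) should give the (Z)-enone F1. Soft enolisation with t-BuMe2SiOSO2CF3/Et3N can only take place toward C1, because C7 is quaternary, and should give the cross-conjugated silyloxytriene F2. Heating (toluene, 160 °C, sealed tube) should bring about the intramolecular Diels–Alder reaction of the terminal diene C10=C1–C2=C3 with the same alkene to the bicyclic silyl enol ether F3. Saegusa–Ito oxidation (Pd(OAc)2, MeCN) then introduces C9=C10 and returns 32. In this variant the C3/C4 relationship depends on the fusion mode of the transition state and has to be checked at F3.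

2. Step 9. Enantiofacial discrimination may be low on an open-chain keto ester whose metal enolate geometry is not fixed.
Fallback (C7 made by C–C bond formation instead of C–O bond formation), from 18 and 14 back to 22. Weinreb amide 18 is acylated onto the lithium enolate of methyl acetate (LiN(i-Pr)2, THF, −78 °C) to give methyl 4-[(tert-butyldimethylsilyl)oxy]-3-oxobutanoate F4. Diazo transfer (4-acetamidobenzenesulfonyl azide, Et3N, MeCN) gives the diazo keto ester F5, and t-BuMe2SiOSO2CF3/Et3N gives the siloxyvinyl diazoacetate F6. Decomposition of F6 with Rh2[(S)-DOSP]4 (1 mol %, pentane, 0 °C) in the presence of racemic alcohol 14 should form the oxonium ylide, whose [2,3]-sigmatropic rearrangement gives the tertiary α-hydroxy ester F7 with the (E)-tiglyl arm. Mild hydrolysis of the silyl enol ether (AcOH, THF/H2O) returns 22.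

3. Step 13. The acetylide or the resulting alkoxide may take the acyl group from the enol ester, or the addition to the neopentyl-type aldehyde may stall.
Fallback (side chain attached after the fragment union), from 27 and 11 back to 29. The magnesium acetylide of diyne 11 (EtMgBr, THF) is added to aldehyde 27 to give the silylated diynol F8. Silver-catalysed protodesilylation (AgNO3, acetone/H2O) gives the terminal diynol F9. The ruthenium-catalysed anti-Markovnikov addition of acid 7 (catalyst and conditions of step 5) to the terminal alkyne of F9 then gives 29.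

**Further compounds**

F1 | step 15 | (1Z,4Z,7S,9E)-9-methyl-6-oxo-7-{1-[(tert-butyldimethylsilyl)oxy]-2-[(triethylsilyl)oxy]-3-(trimethylsilyl)propan-2-yl}-7-[(triethylsilyl)oxy]undeca-1,4,9-trien-1-yl (2E,4E,6R)-4,6-dimethylocta-2,4-dienoate | `CC(C)(C)[Si](C)(C)OCC(O[Si](CC)(CC)CC)(C[Si](C)(C)C)[C@@](C(=O)/C=C\C/C=C\OC(=O)/C=C/C(C)=C/[C@H](C)CC)(O[Si](CC)(CC)CC)C/C(C)=C/C`
F2 | step 15 | (1Z,3E,9E)-6-[(tert-butyldimethylsilyl)oxy]-9-methyl-7-{1-[(tert-butyldimethylsilyl)oxy]-2-[(triethylsilyl)oxy]-3-(trimethylsilyl)propan-2-yl}-7-[(triethylsilyl)oxy]undeca-1,3,5,9-tetraen-1-yl (2E,4E,6R)-4,6-dimethylocta-2,4-dienoate (C7 as in 30) | `CC(C)(C)[Si](C)(C)OCC(O[Si](CC)(CC)CC)(C[Si](C)(C)C)[C@@](C(O[Si](C)(C)C(C)(C)C)=C/C=C/C=C\OC(=O)/C=C/C(C)=C/[C@H](C)CC)(O[Si](CC)(CC)CC)C/C(C)=C/C`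
F3 | step 15 | 8,13-bis[(tert-butyldimethylsilyl)oxy]-7,11-bis[(triethylsilyl)oxy]-12-(trimethylsilyl)eremophila-1,8-dien-3-yl (2E,4E,6R)-4,6-dimethylocta-2,4-dienoate (C3, C4, C5, C7 as in 32; C10 open) | `CC(C)(C)[Si](C)(C)OCC(O[Si](CC)(CC)CC)(C[Si](C)(C)C)[C@@]1(O[Si](CC)(CC)CC)C[C@]2(C)C(C=C1O[Si](C)(C)C(C)(C)C)C=C[C@H](OC(=O)/C=C/C(C)=C/[C@H](C)CC)[C@H]2C`
F4 | step 9 | methyl 4-[(tert-butyldimethylsilyl)oxy]-3-oxobutanoate | `COC(=O)CC(=O)CO[Si](C)(C)C(C)(C)C`
F5 | step 9 | methyl 4-[(tert-butyldimethylsilyl)oxy]-2-diazo-3-oxobutanoate | `COC(=O)C(=[N+]=[N-])C(=O)CO[Si](C)(C)C(C)(C)C`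
F6 | step 9 | methyl 3,4-bis[(tert-butyldimethylsilyl)oxy]-2-diazobut-3-enoate | `COC(=O)C(=[N+]=[N-])C(O[Si](C)(C)C(C)(C)C)=CO[Si](C)(C)C(C)(C)C`
F7 | step 9 | methyl (2S,4E)-2-{1,2-bis[(tert-butyldimethylsilyl)oxy]ethenyl}-2-hydroxy-4-methylhex-4-enoate | `CC(C)(C)[Si](C)(C)OC=C(O[Si](C)(C)C(C)(C)C)[C@@](C(=O)OC)(O)C/C(C)=C/C`
F8 | step 13 | (2E,5R)-5-{1-[(tert-butyldimethylsilyl)oxy]-2-[(triethylsilyl)oxy]-3-(trimethylsilyl)propan-2-yl}-3-methyl-5-[(triethylsilyl)oxy]-11-(trimethylsilyl)undec-2-ene-7,10-diyn-6-ol (C6 epimers; C5 as C7 of 27) | `CC(C)(C)[Si](C)(C)OCC(O[Si](CC)(CC)CC)(C[Si](C)(C)C)[C@@](C(O)C#CCC#C[Si](C)(C)C)(O[Si](CC)(CC)CC)C/C(C)=C/C`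
F9 | step 13 | (2E,5R)-5-{1-[(tert-butyldimethylsilyl)oxy]-2-[(triethylsilyl)oxy]-3-(trimethylsilyl)propan-2-yl}-3-methyl-5-[(triethylsilyl)oxy]undec-2-ene-7,10-diyn-6-ol (C6 epimers) | `CC(C)(C)[Si](C)(C)OCC(O[Si](CC)(CC)CC)(C[Si](C)(C)C)[C@@](C(O)C#CCC#C)(O[Si](CC)(CC)CC)C/C(C)=C/C`
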